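**Retrosynthetic overview**
1. Target 19 ⇐ catalyst-controlled reduction of enone 18 (sets C15); 18 ⇐ acyl substitution joining a decalin Weinreb amide to a ring-opened cyclogeranyl-lithium (C15–CH2 bond).
2. Decalin half ⇐ Wittig extension of the lactol of δ-lactone 5; C13 is already the lactone carbonyl, so no homologation is needed.
3. Lactone 5 ⇐ one proton-initiated asymmetric tricyclization of achiral (E,E)-farnesylacetic acid 4: ring A, ring B and the lactone ring close together and fix C5, C8, C9 and C10.
4. Cyclohexane half ⇐ 3-methylcyclohexenone; its stereocentre is set by asymmetric cyclopropanation, and the exocyclic methylene is released when the cyclopropylmethyl-lithium opens.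
5. Ring order: rings A + B + δ-lactone (step 2), lactone opened (step 3); cyclopropane made (step 6) and opened (step 8); the six-membered ring of the right half is bought in.

Assumption: locants C5–C15 follow labdane numbering of the decalin half and its chain; (2E,6E)-farnesyl bromide, phosphorane 6 and both antipodes of the Charette dioxaborolane are taken as catalogue items.

**Step 1**
Reactants: 1 (2E,6E)-farnesyl bromide; 2 acetic acid
Product: 4 (4E,8E)-5,9,13-trimethyltetradeca-4,8,12-trienoic acid, via dilithium acetate dianion 3 (not isolated)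
Conditions: LiN(i-Pr)2 (2.2 equiv), THF–DMPU, 0 °C; then 1, 0 °C → rt; aq. HCl
Reagents that add atoms: none
Why: Alkylation of the carboxylic acid dianion (enolate SN2 alkylation) at the primary allylic bromide adds the two-carbon acid arm without touching either (E)-alkene, and no stereocentre is formed.

**Step 2**
Reactants: 4 (4E,8E)-5,9,13-trimethyltetradeca-4,8,12-trienoic acid
Product: 5 (+)-ambreinolide [(4aR,6aS,10aS,10bR)-4a,7,7,10a-tetramethyldodecahydro-1H-benzo[f]chromen-3-one]
Conditions: confined chiral imidodiphosphorimidate (IDPi) Brønsted acid (5 mol %; the antipode that gives the natural ambrox series), (CF3)3COH, −40 °C; recrystallize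
Reagents that add atoms: none
Why: Proposed new method: the confined chiral acid protonates the terminal isopropylidene group while the (E,E)-triene is folded chair–chair in its pocket, so anti addition across both alkenes closes ring A and ring B and the carboxyl oxygen captures the C8 cation from the α face, setting C5, C8, C9 and C10 in one catalyst-controlled event; the closest known reactions are the catalytic asymmetric proton-initiated cyclization of homofarnesol to ambrox, the chiral-acid lactonizing cyclization of homofarnesic acid to sclareolide and the racemic acid-mediated cyclization of this same acid to ambreinolide (biomimetic cationic polyene cyclization).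

**Step 3**
Reactants: 5 (+)-ambreinolide; 6 ethyl 2-(triphenylphosphoranylidene)propanoate
Product: 8 ethyl (2E)-5-[(1R,2R,4aS,8aS)-2-hydroxy-2,5,5,8a-tetramethyldecahydronaphthalen-1-yl]-2-methylpent-2-enoate, via lactol 7 (not isolated)
Conditions: i-Bu2AlH (1.1 equiv), toluene, −78 °C; MeOH (1 equiv); then 6, 80 °C; aq. KNaC4H4O6
Reagents that add atoms: none
Why: Partial hydride reduction of the δ-lactone stops at the lactol, whose open hydroxy-aldehyde form is trapped by the stabilized ylide in an E-selective Wittig olefination that also frees the C8 tertiary alcohol, with no stereocentre changed.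

**Step 4**
Reactants: 9 3-methylcyclohex-2-en-1-one
Product: 11 3,3-dimethylcyclohex-1-en-1-yl trifluoromethanesulfonate, via magnesium enolate 10 (not isolated)
Conditions: MeMgBr, CuBr·SMe2 (5 mol %), THF, −40 → 0 °C; then N-(5-chloropyridin-2-yl)bis(trifluoromethanesulfonimide), −78 °C → rt; H2O
Reagents that add atoms: methylmagnesium bromide, C[Mg]Br; N-(5-chloropyridin-2-yl)bis(trifluoromethanesulfonimide), FC(F)(F)S(=O)(=O)N(c1ccc(Cl)cn1)S(=O)(=O)C(F)(F)F
Why: Copper-catalysed conjugate addition of the Grignard reagent builds the gem-dimethyl carbon and gives the enolate regiospecifically on the side of that carbon, which is trapped on oxygen as the enol triflate; no stereocentre is formed.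

**Step 5**
Reactants: 11 3,3-dimethylcyclohex-1-en-1-yl trifluoromethanesulfonate
Product: 12 (3,3-dimethylcyclohex-1-en-1-yl)methanol
Conditions: Bu3SnCH2OH, Pd(PPh3)4 (5 mol %), LiCl, 1,4-dioxane, 100 °C
Reagents that add atoms: (tributylstannyl)methanol, OC[Sn](CCCC)(CCCC)CCCC
Why: Migita–Kosugi–Stille cross-coupling replaces the triflate by CH2OH with the double bond held in place next to the gem-dimethyl carbon.

**Step 6**
Reactants: 12 (3,3-dimethylcyclohex-1-en-1-yl)methanol
Product: 13 [(1R,6S)-5,5-dimethylbicyclo[4.1.0]heptan-1-yl]methanol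
Conditions: Et2Zn, CH2I2, DME, CH2Cl2, −10 °C [Zn(CH2I)2·DME]; (4S,5S)-2-butyl-N,N,N′,N′-tetramethyl-1,3,2-dioxaborolane-4,5-dicarboxamide (1.2 equiv); 0 °C → rt
Reagents that add atoms: diiodomethane, ICI
Why: Charette asymmetric Simmons–Smith cyclopropanation, in which the zinc alkoxide bound to the chiral dioxaborolane directs CH2 to one alkene face and so fixes the ring CH carbon that becomes the stereocentre next to the exocyclic methylene; the (S,S) ligand is chosen because the (R,R) ligand gives the (S,S) cyclopropane from cinnamyl alcohol, which corresponds to attack on the opposite face from the one needed here.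

**Step 7**
Reactants: 13 [(1R,6S)-5,5-dimethylbicyclo[4.1.0]heptan-1-yl]methanol
Product: 14 (1R,6S)-1-(iodomethyl)-5,5-dimethylbicyclo[4.1.0]heptane
Conditions: I2, PPh3, imidazole, CH2Cl2, 0 °C
Reagents that add atoms: iodine, II
Why: Appel-type iodination of the primary alcohol by SN2 displacement leaves both cyclopropane stereocentres untouched.

**Step 8**
Reactants: 14 (1R,6S)-1-(iodomethyl)-5,5-dimethylbicyclo[4.1.0]heptane; 8 ethyl (2E)-5-[(1R,2R,4aS,8aS)-2-hydroxy-2,5,5,8a-tetramethyldecahydronaphthalen-1-yl]-2-methylpent-2-enoate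
Product: 18 (3E)-1-[(1S)-2,2-dimethyl-6-methylidenecyclohexyl]-6-[(1R,2R,4aS,8aS)-2-hydroxy-2,5,5,8a-tetramethyldecahydronaphthalen-1-yl]-3-methylhex-3-en-2-one, via cyclopropylmethyllithium 15 (not isolated), via homoallyllithium 16 (not isolated), via Weinreb amide 17 (not isolated)
Conditions: flask A: 8, MeNH(OMe)·HCl (1.5 equiv), i-PrMgCl (4 equiv), THF, −20 °C; flask B: 14 (1.5 equiv), t-BuLi (3 equiv), Et2O–pentane, −78 °C then 0 °C; B into A, −78 → 0 °C; H2O
Reagents that add atoms: none
Why: Iodine–lithium exchange gives a cyclopropylmethyllithium that opens on warming (cyclopropylcarbinyl-to-homoallyl organolithium rearrangement) towards the primary carbanion, creating the exocyclic methylene while the ring CH stereocentre is retained, and this organolithium acylates the Weinreb amide made in situ from ester 8 (Weinreb ketone synthesis), so addition stops at the ketone while the C8 magnesium alkoxide stays inert.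

**Step 9**
Reactants: 18 (3E)-1-[(1S)-2,2-dimethyl-6-methylidenecyclohexyl]-6-[(1R,2R,4aS,8aS)-2-hydroxy-2,5,5,8a-tetramethyldecahydronaphthalen-1-yl]-3-methylhex-3-en-2-one
Product: 19 (1R,2R,4aS,8aS)-1-[(3E,5R)-6-[(1S)-2,2-dimethyl-6-methylidenecyclohexyl]-5-hydroxy-4-methylhex-3-en-1-yl]-2,5,5,8a-tetramethyldecahydronaphthalen-2-ol
Conditions: (S)-2-methyl-CBS-oxazaborolidine (20 mol %), catecholborane (2.5 equiv), toluene, −78 °C; MeOH–H2O
Reagents that add atoms: none
Why: Corey–Bakshi–Shibata reduction, in which the α-methylalkenyl group acts as the large substituent so the (S)-oxazaborolidine delivers hydride to the face that gives the (R)-carbinol (same sense as acetophenone to (R)-1-phenylethanol) under catalyst control, while catecholborane at −78 °C leaves the exocyclic alkene untouched.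

**Compound list**
1 | (2E,6E)-farnesyl bromide [(2E,6E)-1-bromo-3,7,11-trimethyldodeca-2,6,10-triene] | CC(C)=CCC/C(C)=C/CC/C(C)=C/CBr | starting material
2 | acetic acid | CC(=O)O | starting material
3 | dilithium acetate dianion | [Li+].[Li+].[CH2-]C(=O)[O-] | intermediate
4 | (4E,8E)-5,9,13-trimethyltetradeca-4,8,12-trienoic acid (farnesylacetic acid) | CC(C)=CCC/C(C)=C/CC/C(C)=C/CCC(=O)O | intermediate
5 | (+)-ambreinolide, (4aR,6aS,10aS,10bR)-4a,7,7,10a-tetramethyldodecahydro-1H-benzo[f]chromen-3-one (trans-fused δ-lactone between the C13 acid and the 8α-oxygen) | O=C1CC[C@@H]2[C@@]3(C)CCCC(C)(C)[C@@H]3CC[C@@]2(C)O1 | intermediate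
6 | ethyl 2-(triphenylphosphoranylidene)propanoate | CCOC(=O)C(C)=P(c1ccccc1)(c1ccccc1)c1ccccc1 | starting material
7 | lactol of 5, (4aR,6aS,10aS,10bR)-4a,7,7,10a-tetramethyldodecahydro-1H-benzo[f]chromen-3-ol (anomer mixture) | OC1CC[C@@H]2[C@@]3(C)CCCC(C)(C)[C@@H]3CC[C@@]2(C)O1 | intermediate
8 | ethyl (2E)-5-[(1R,2R,4aS,8aS)-2-hydroxy-2,5,5,8a-tetramethyldecahydronaphthalen-1-yl]-2-methylpent-2-enoate | CCOC(=O)/C(C)=C/CC[C@@H]1[C@@]2(C)CCCC(C)(C)[C@@H]2CC[C@@]1(C)O | intermediate
9 | 3-methylcyclohex-2-en-1-one | CC1=CC(=O)CCC1 | starting material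
10 | bromomagnesium 3,3-dimethylcyclohex-1-en-1-olate | CC1(C)CCCC(O[Mg]Br)=C1 | intermediate
11 | 3,3-dimethylcyclohex-1-en-1-yl trifluoromethanesulfonate | CC1(C)CCCC(OS(=O)(=O)C(F)(F)F)=C1 | intermediate
12 | (3,3-dimethylcyclohex-1-en-1-yl)methanol | CC1(C)CCCC(CO)=C1 | intermediate
13 | [(1R,6S)-5,5-dimethylbicyclo[4.1.0]heptan-1-yl]methanol | OC[C@@]12CCCC(C)(C)[C@@H]1C2 | intermediate
14 | (1R,6S)-1-(iodomethyl)-5,5-dimethylbicyclo[4.1.0]heptane | IC[C@@]12CCCC(C)(C)[C@@H]1C2 | intermediate
15 | [(5,5-dimethylbicyclo[4.1.0]heptan-1-yl)methyl]lithium, same spatial arrangement as 14 (formally 1S,6S because CH2Li ranks lowest) | [Li]C[C@@]12CCCC(C)(C)[C@@H]1C2 | intermediate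
16 | {[(1S)-2,2-dimethyl-6-methylidenecyclohexyl]methyl}lithium | C=C1CCCC(C)(C)[C@@H]1C[Li] | intermediate
17 | (2E)-5-[(1R,2R,4aS,8aS)-2-hydroxy-2,5,5,8a-tetramethyldecahydronaphthalen-1-yl]-N-methoxy-N,2-dimethylpent-2-enamide (in the flask as its chloromagnesium alkoxide) | CON(C)C(=O)/C(C)=C/CC[C@@H]1[C@@]2(C)CCCC(C)(C)[C@@H]2CC[C@@]1(C)O | intermediate
18 | (3E)-1-[(1S)-2,2-dimethyl-6-methylidenecyclohexyl]-6-[(1R,2R,4aS,8aS)-2-hydroxy-2,5,5,8a-tetramethyldecahydronaphthalen-1-yl]-3-methylhex-3-en-2-one | C=C1CCCC(C)(C)[C@@H]1CC(=O)/C(C)=C/CC[C@@H]1[C@@]2(C)CCCC(C)(C)[C@@H]2CC[C@@]1(C)O | intermediate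
19 | (1R,2R,4aS,8aS)-1-[(3E,5R)-6-[(1S)-2,2-dimethyl-6-methylidenecyclohexyl]-5-hydroxy-4-methylhex-3-en-1-yl]-2,5,5,8a-tetramethyldecahydronaphthalen-2-ol | C=C1CCCC(C)(C)[C@@H]1C[C@@H](O)/C(C)=C/CC[C@@H]1[C@@]2(C)CCCC(C)(C)[C@@H]2CC[C@@]1(C)O | target

**Totals**
Total step count: 9. Longest linear sequence: 6 (steps 4, 5, 6, 7, 8, 9); the decalin branch is 5 (steps 1, 2, 3, 8, 9).

**Steps most likely to fail, with fallbacks**

Step 2 (acid-terminated asymmetric tricyclization; six-membered lactone closure with a carboxylic acid is an extrapolation and may give low ee or stop at monocyclic acids). The fallback sets out from 4: reduce the acid with LiAlH4 (Et2O, 0 °C) to (4E,8E)-5,9,13-trimethyltetradeca-4,8,12-trien-1-ol F1, run the same chiral-acid cyclization with the hydroxyl group as terminating nucleophile (the ambrox-type closure, here to a six-membered ether) to give the tricyclic ether (4aR,6aS,10aS,10bR)-4a,7,7,10a-tetramethyldodecahydro-1H-benzo[f]chromene F2, and oxidize the O–CH2 group with RuCl3 (cat.)/NaIO4 in CCl4–MeCN–H2O; this comes back to the route at lactone 5.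

Step 6 (cyclopropanation of an alkene flanked by a quaternary carbon may be slow or poorly enantioselective). The fallback sets out from 12: a Johnson–Claisen rearrangement (MeC(OEt)3, EtCO2H cat., 140 °C) makes the C–C bond and the exocyclic methylene at once and gives racemic ethyl 2-(2,2-dimethyl-6-methylidenecyclohexyl)acetate F3; saponify (LiOH) and resolve the acid through its salt with one antipode of 1-phenylethylamine to 2-[(1S)-2,2-dimethyl-6-methylidenecyclohexyl]acetic acid F4; re-esterify (MeI, K2CO3) to methyl 2-[(1S)-2,2-dimethyl-6-methylidenecyclohexyl]acetate F5; add LiCH(CH3)P(O)(OEt)2 to obtain diethyl {4-[(1S)-2,2-dimethyl-6-methylidenecyclohexyl]-3-oxobutan-2-yl}phosphonate F6; and join F6 to lactol 7 (isolated after a tartrate work-up of the i-Bu2AlH reduction) by Horner–Wadsworth–Emmons olefination (Ba(OH)2, wet THF). This comes back to the route at enone 18 and bypasses the organolithium chemistry altogether.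

Step 8 (in situ amide formation from a hindered α-methyl enoate followed by acylation with a precious, ring-opened organolithium). The fallback sets out from 14 and uses lactol 7 in isolated form: olefinate 7 with 2-(triphenylphosphoranylidene)propanal (toluene, 90 °C) to (2E)-5-[(1R,2R,4aS,8aS)-2-hydroxy-2,5,5,8a-tetramethyldecahydronaphthalen-1-yl]-2-methylpent-2-enal F7, add organolithium 16 (made from 14 as in step 8, 2.2 equiv because of the free hydroxyl) to give the C15-epimeric mixture of 19, (3E)-1-[(1S)-2,2-dimethyl-6-methylidenecyclohexyl]-6-[(1R,2R,4aS,8aS)-2-hydroxy-2,5,5,8a-tetramethyldecahydronaphthalen-1-yl]-3-methylhex-3-en-2-ol F8, and oxidize the allylic alcohol selectively with MnO2 (CH2Cl2). This comes back to the route at enone 18.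

**Further compounds**
F1 | step 2 | (4E,8E)-5,9,13-trimethyltetradeca-4,8,12-trien-1-ol | CC(C)=CCC/C(C)=C/CC/C(C)=C/CCCO
F2 | step 2 | (4aR,6aS,10aS,10bR)-4a,7,7,10a-tetramethyldodecahydro-1H-benzo[f]chromene | C1CC[C@@H]2[C@@]3(C)CCCC(C)(C)[C@@H]3CC[C@@]2(C)O1
F3 | step 6 | ethyl 2-(2,2-dimethyl-6-methylidenecyclohexyl)acetate (racemic) | C=C1CCCC(C)(C)C1CC(=O)OCC
F4 | step 6 | 2-[(1S)-2,2-dimethyl-6-methylidenecyclohexyl]acetic acid | C=C1CCCC(C)(C)[C@@H]1CC(=O)O
F5 | step 6 | methyl 2-[(1S)-2,2-dimethyl-6-methylidenecyclohexyl]acetate | C=C1CCCC(C)(C)[C@@H]1CC(=O)OC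
F6 | step 6 | diethyl {4-[(1S)-2,2-dimethyl-6-methylidenecyclohexyl]-3-oxobutan-2-yl}phosphonate | C=C1CCCC(C)(C)[C@@H]1CC(=O)C(C)P(=O)(OCC)OCC
F7 | step 8 | (2E)-5-[(1R,2R,4aS,8aS)-2-hydroxy-2,5,5,8a-tetramethyldecahydronaphthalen-1-yl]-2-methylpent-2-enal | O=C/C(C)=C/CC[C@@H]1[C@@]2(C)CCCC(C)(C)[C@@H]2CC[C@@]1(C)O
F8 | step 8 | (3E)-1-[(1S)-2,2-dimethyl-6-methylidenecyclohexyl]-6-[(1R,2R,4aS,8aS)-2-hydroxy-2,5,5,8a-tetramethyldecahydronaphthalen-1-yl]-3-methylhex-3-en-2-ol (both C2 epimers) | C=C1CCCC(C)(C)[C@@H]1CC(O)/C(C)=C/CC[C@@H]1[C@@]2(C)CCCC(C)(C)[C@@H]2CC[C@@]1(C)O
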